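The pyranone ring C is opened across C3–C4 and O1–C8a. The feature used is the 1,3-relationship between the C4 carbonyl carbon and the oxygen-bearing C8a of ring A: a 2-fluorobenzoate carries both as electrophiles, and the C3–C2–O1 unit is the ambident enolate of 3',4'-dimethoxyacetophenone. In one operation, Claisen condensation and then SNAr by the diketonate oxygen join a fully substituted, diprenylated ring A ester to the ketone and give the flavone. C2 is set afterwards by ligand-controlled copper hydride conjugate reduction, and the acid work-up of that step also removes the phenol protecting group.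

Key step: step 4

Assumption: (S)-DTBM-SEGPHOS is taken as the ligand enantiomer whose copper hydride delivers hydride to the Re face of C2 (giving 2S); if the sense is the opposite one, the (R)-ligand is used with nothing else changed.

Step 1
Reactants: 1 methyl 2-fluoro-4-hydroxybenzoate
Product: 2 methyl 3,5-dibromo-2-fluoro-4-hydroxybenzoate
Conditions: Br2 (2.1 equiv), AcOH, rt
Reagents that add atoms: bromine (BrBr)
Why: Electrophilic aromatic bromination should go to both positions ortho to the hydroxyl (C3 and C5), because the para position is blocked by the ester and the fluorine and ester direct to the same two carbons.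

Step 2
Reactants: 2 methyl 3,5-dibromo-2-fluoro-4-hydroxybenzoate
Product: 3 methyl 3,5-dibromo-2-fluoro-4-(methoxymethoxy)benzoate
Conditions: NaH, MOMCl, DMF, 0 °C to rt
Reagents that add atoms: chloromethyl methyl ether (COCCl)
Why: Williamson-type O-alkylation of the acidic, hindered phenoxide with the small and very reactive chloromethyl ether should give the base-stable MOM acetal needed for steps 3 and 4.

Step 3
Reactants: 3 methyl 3,5-dibromo-2-fluoro-4-(methoxymethoxy)benzoate; 4 prenyl bromide (1-bromo-3-methylbut-2-ene)
Product: 6 methyl 2-fluoro-4-(methoxymethoxy)-3,5-bis(3-methylbut-2-en-1-yl)benzoate, via prenylzinc bromide 5 (not isolated)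
Conditions: 4 (3 equiv), Zn dust, LiCl, THF, 0 °C; then 3, Pd(OAc)2 (4 mol %), CPhos (8 mol %), THF, rt
Reagents that add atoms: none
Why: Double Negishi cross-coupling: CPhos-ligated zerovalent palladium inserts into each C–Br bond, and fast reductive elimination from the η1-prenyl complex at its primary carbon should give the linear prenyl group at both positions, with ester, fluoride and acetal left alone by the organozinc.

Step 4
Reactants: 6 methyl 2-fluoro-4-(methoxymethoxy)-3,5-bis(3-methylbut-2-en-1-yl)benzoate; 7 3',4'-dimethoxyacetophenone
Product: 9 2-(3,4-dimethoxyphenyl)-7-(methoxymethoxy)-6,8-bis(3-methylbut-2-en-1-yl)-4H-chromen-4-one, via potassium diketonate 8 (not isolated)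
Conditions: 7 (1.1 equiv), KN(SiMe3)2 (2.2 equiv), THF, −78 °C; 6, −78 °C to rt; AcOH (1.2 equiv); THF exchanged for DMF, K2CO3, 100 °C
Reagents that add atoms: none
Why: The potassium enolate of 7 attacks the ester carbonyl of 6 (Claisen condensation, C3–C4) and methoxide is expelled; the diketone is trapped as its enolate 8, which makes C-acylation the thermodynamic outcome whatever the initial C/O ratio. After the methoxide is neutralised, the distal enolate oxygen of 8 (the former ketone oxygen, the future O1) adds to the fluorine-bearing C8a, the Meisenheimer anion is stabilised through C4a by the C4 carbonyl, and loss of fluoride gives the aromatic pyranone (intramolecular SNAr, O1–C8a). The closest known reactions are the base-mediated O-arylation of 1-(2-haloaryl)-1,3-diketones to chromones and the Grohe-type cycloacylation route to 4-quinolones. Ring C closes in a six-membered mode at the trigonal C8a, 6-endo with respect to the C8a–C4a bond that relays the charge to the carbonyl; attack by C3 instead of oxygen would need a four-membered ring, so only O-arylation is possible. No stereocentre is formed, since C2 stays trigonal until step 5. The step needs acylation to outrun any intermolecular displacement of fluoride: the C–F bond is activated only by the ortho acyl group, the C7 acetal oxygen is meta to C8a and does not donate into the attacked carbon, and neutralising the methoxide before heating removes the one competing nucleophile and spares the prenyl groups from base-induced isomerisation.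

Step 5
Reactants: 9 2-(3,4-dimethoxyphenyl)-7-(methoxymethoxy)-6,8-bis(3-methylbut-2-en-1-yl)-4H-chromen-4-one
Product: 12 IN0946, (2S)-2-(3,4-dimethoxyphenyl)-7-hydroxy-6,8-bis(3-methylbut-2-en-1-yl)chroman-4-one, via silyl enol ether 10 (not isolated), via MOM-protected flavanone 11 (not isolated)
Conditions: Cu(OAc)2 (5 mol %), (S)-DTBM-SEGPHOS (5.5 mol %), (EtO)2MeSiH (3 equiv), toluene, 0 °C to rt; then 2 M HCl in MeOH, 40 °C
Reagents that add atoms: none
Why: Ligand-controlled copper hydride asymmetric conjugate reduction (1,4-hydrosilylation) of the chromone should deliver hydride to the Re face of C2 under control of the chiral bisphosphine and set the (2S) centre, the copper enolate being silylated to 10 so that the β-aryloxy ketone never meets base (no retro-oxa-Michael racemisation), after which methanolic HCl should hydrolyse the enol ether to 11 and cleave the MOM acetal by acetal exchange without touching the prenyl groups or the stereocentre.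

Compound list
1 | methyl 2-fluoro-4-hydroxybenzoate | COC(=O)c1ccc(O)cc1F | starting material
2 | methyl 3,5-dibromo-2-fluoro-4-hydroxybenzoate | COC(=O)c1cc(Br)c(O)c(Br)c1F | intermediate
3 | methyl 3,5-dibromo-2-fluoro-4-(methoxymethoxy)benzoate | COC(=O)c1cc(Br)c(OCOC)c(Br)c1F | intermediate
4 | prenyl bromide (1-bromo-3-methylbut-2-ene) | CC(C)=CCBr | starting material
5 | prenylzinc bromide | CC(C)=CC[Zn]Br | intermediate
6 | methyl 2-fluoro-4-(methoxymethoxy)-3,5-bis(3-methylbut-2-en-1-yl)benzoate | COC(=O)c1cc(CC=C(C)C)c(OCOC)c(CC=C(C)C)c1F | intermediate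
7 | 3',4'-dimethoxyacetophenone | CC(=O)c1ccc(OC)c(OC)c1 | starting material
8 | 1-(3,4-dimethoxyphenyl)-3-[2-fluoro-4-(methoxymethoxy)-3,5-bis(3-methylbut-2-en-1-yl)phenyl]propane-1,3-dione, present as its potassium enolate | COc1ccc(C(=O)CC(=O)c2cc(CC=C(C)C)c(OCOC)c(CC=C(C)C)c2F)cc1OC | intermediate
9 | 2-(3,4-dimethoxyphenyl)-7-(methoxymethoxy)-6,8-bis(3-methylbut-2-en-1-yl)-4H-chromen-4-one | COc1ccc(-c2cc(=O)c3cc(CC=C(C)C)c(OCOC)c(CC=C(C)C)c3o2)cc1OC | intermediate
10 | (2S)-4-[diethoxy(methyl)silyloxy]-2-(3,4-dimethoxyphenyl)-7-(methoxymethoxy)-6,8-bis(3-methylbut-2-en-1-yl)-2H-chromene | COc1ccc([C@@H]2C=C(O[Si](C)(OCC)OCC)c3cc(CC=C(C)C)c(OCOC)c(CC=C(C)C)c3O2)cc1OC | intermediate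
11 | (2S)-2-(3,4-dimethoxyphenyl)-7-(methoxymethoxy)-6,8-bis(3-methylbut-2-en-1-yl)chroman-4-one | COc1ccc([C@@H]2CC(=O)c3cc(CC=C(C)C)c(OCOC)c(CC=C(C)C)c3O2)cc1OC | intermediate
12 | IN0946, (2S)-2-(3,4-dimethoxyphenyl)-7-hydroxy-6,8-bis(3-methylbut-2-en-1-yl)chroman-4-one | COc1ccc([C@@H]2CC(=O)c3cc(CC=C(C)C)c(O)c(CC=C(C)C)c3O2)cc1OC | target

Total step count: 5
Longest linear sequence: 5 steps (1 → 2 → 3 → 6 → 9 → 12)

Steps most likely to fail

1. Step 5. What may go wrong: hydride transfer to C2 with poor facial discrimination, or slow turnover, because the 2-aryl vinylogous ester is a less reactive and less differentiated acceptor than a 2-alkylchromone. Fallback: from 9, non-selective 1,4-reduction with LiBH(s-Bu)3 in THF at −78 °C should give the racemic MOM-protected flavanone F1. Kinetic resolution of F1 by asymmetric transfer hydrogenation (Cp*RhCl[(R,R)-TsDPEN], HCO2H/Et3N, EtOAc, run to about half conversion) should reduce the (2R)-ketone to the cis-(2R,4R)-flavan-4-ol F2 and leave the (2S)-ketone, which is 11. After separation from F2, 11 is taken through the methanolic HCl stage of step 5 to 12.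

2. Step 4. What may go wrong: slow ring closure of the anionic, hindered and electron-rich diketonate at C8a, so that retro-Claisen cleavage or intermolecular attack at the C–F carbon takes over. Fallback: from 6, lithium (3,4-dimethoxyphenyl)acetylide (from 4-ethynyl-1,2-dimethoxybenzene and n-BuLi) with BF3·OEt2 in THF at −78 °C should give the ynone F3. Here the C–F carbon sits ortho to a neutral ketone and no alkoxide accompanies the ring closure. Treating F3 with benzaldoxime and K2CO3 in DMSO at 80 °C should then give 9: the oxime acts as a hydroxide surrogate, transferring oxygen to the fluoroarene or to the ynone with loss of benzonitrile, and the ring closes.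

3. Step 3. What may go wrong: incomplete oxidative addition at the C–Br bond flanked by fluorine and the acetal, allyl isomerisation on palladium leading to branched (reverse-prenyl) coupling, or addition of the allylic zinc reagent to the ester. Fallback: from 3, double Stille coupling with allyltributylstannane (Pd(PPh3)4, toluene, 100 °C) should give the diallyl ester F4. Cross-metathesis of F4 with 2-methylbut-2-ene (second-generation Grubbs catalyst, RuCl2(H2IMes)(PCy3)(=CHPh), CH2Cl2, 40 °C) should convert both allyl groups into prenyl groups and give 6.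

Further compounds
F1 | step 5 | racemic 2-(3,4-dimethoxyphenyl)-7-(methoxymethoxy)-6,8-bis(3-methylbut-2-en-1-yl)chroman-4-one | COc1ccc(C2CC(=O)c3cc(CC=C(C)C)c(OCOC)c(CC=C(C)C)c3O2)cc1OC
F2 | step 5 | (2R,4R)-2-(3,4-dimethoxyphenyl)-7-(methoxymethoxy)-6,8-bis(3-methylbut-2-en-1-yl)chroman-4-ol | COc1ccc([C@H]2C[C@@H](O)c3cc(CC=C(C)C)c(OCOC)c(CC=C(C)C)c3O2)cc1OC
F3 | step 4 | 3-(3,4-dimethoxyphenyl)-1-[2-fluoro-4-(methoxymethoxy)-3,5-bis(3-methylbut-2-en-1-yl)phenyl]prop-2-yn-1-one | COc1ccc(C#CC(=O)c2cc(CC=C(C)C)c(OCOC)c(CC=C(C)C)c2F)cc1OC
F4 | step 3 | methyl 3,5-diallyl-2-fluoro-4-(methoxymethoxy)benzoate | COC(=O)c1cc(CC=C)c(OCOC)c(CC=C)c1F
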